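The three upper units come from (−)-epicatechin; the lower catechin unit is built de novo around its ring C. Everything rests on disconnecting C3–C4 of that ring: the C4 methylene and O1 sit ortho on ring A, the pattern of a salicylaldehyde, and C3 is the α-carbon of a cinnamaldehyde. One amine-catalysed oxa-Michael/aldol domino joins a phloroglucinol salicylaldehyde to a 3,4-dibenzyloxycinnamaldehyde, sets C2 (O1–C2) enantioselectively and closes ring C through C3–C4. Decarbonylation and hydroboration on the face opposite the C2 aryl group then give tetra-O-benzylcatechin, which is extended three times at C8 by a C4-activated epicatechin unit and debenzylated.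

Key step: step 3

Remark: the target is read from its SMILES as epicatechin-(4β→8)-epicatechin-(4β→8)-epicatechin-(4β→8)-catechin. Flavan numbering (O1, C2, C3, C4, C4a, C5–C8, C8a; rings A, B, C) is used throughout, and the 2-aryl groups are α in all four units.

Remark: activation of 15 with TMSOTf in steps 8 to 10 re-forms the flavan-4-yl cation through which step 7 passes; this cation carries its number, 14, from step 7.

Step 1
Reactants: 1 3,5-bis(benzyloxy)phenol
Product: 3 2,4-bis(benzyloxy)-6-hydroxybenzaldehyde, via magnesium ortho-hydroxymethyl phenoxide 2 (not isolated)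
Conditions: (CH2O)n, MgCl2, Et3N, MeCN, reflux; aqueous HCl work-up
Reagents that add atoms: paraformaldehyde (formaldehyde), C=O
Why: Casnati–Skattebøl ortho-formylation, in which the magnesium phenoxide delivers formaldehyde to one of the two equivalent ortho carbons and the magnesium alkoxide 2 is oxidised by hydride transfer to a second formaldehyde.

Step 2
Reactants: 4 3,4-bis(benzyloxy)benzaldehyde
Product: 5 (E)-3-[3,4-bis(benzyloxy)phenyl]prop-2-enal
Conditions: Ph3P=CHCHO (1.1 equiv), toluene, 80 °C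
Reagents that add atoms: (triphenylphosphoranylidene)acetaldehyde, O=CC=P(c1ccccc1)(c1ccccc1)c1ccccc1
Why: Wittig olefination with a formyl-stabilised ylide should give the (E)-enal, and only a slight excess of ylide is used to limit a second homologation.

Step 3
Reactants: 3 2,4-bis(benzyloxy)-6-hydroxybenzaldehyde; 5 (E)-3-[3,4-bis(benzyloxy)phenyl]prop-2-enal
Product: 8 (R)-5,7-bis(benzyloxy)-2-[3,4-bis(benzyloxy)phenyl]-2H-chromene-3-carbaldehyde, via oxa-Michael enamine 6 (not isolated), via aldol iminium salt 7 (not isolated)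
Conditions: (S)-2-[diphenyl(trimethylsilyloxy)methyl]pyrrolidine (20 mol%), 2-nitrobenzoic acid (20 mol%), 4 Å molecular sieves, toluene, 0 °C to rt
Reagents that add atoms: none
Why: The amine condenses with 5 to an (E)-iminium ion, the phenol oxygen of 3 adds to its β-carbon (oxa-Michael, bond O1–C2) to give enamine 6, whose nucleophilic carbon (the future C3) attacks the ortho formyl carbon (the future C4) in an intramolecular aldol addition to 7, and E1cB loss of water with hydrolysis of the unsaturated iminium ion releases 8 and the catalyst. The closest known reaction type is the organocatalytic asymmetric domino oxa-Michael/aldol condensation of salicylaldehydes with enals (iminium–enamine cascade). Ring C is closed by the C3–C4 bond in a 6-(enolexo)-exo-trig aldol cyclisation, the O1–C2 bond having been made intermolecularly just before. C2 is the only stereocentre that survives and is catalyst-controlled: the CPh2(OSiMe3) group shields one face of the s-trans iminium ion, so the phenol adds from the other face and places the aryl group α (R in 8, the 2R series of catechin), while the C3 and C4 centres of 7 are erased on dehydration. The step needs O- rather than C-attack by ring A and cross- rather than self-condensation: the formyl group of 3 deactivates the ring carbons and cannot form an enamine, only 5 gives a conjugated iminium ion, the aldol acceptor is held ortho to the new ether, and the irreversible dehydration pulls the reversible oxa-Michael step forward.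

Step 4
Reactants: 8 (R)-5,7-bis(benzyloxy)-2-[3,4-bis(benzyloxy)phenyl]-2H-chromene-3-carbaldehyde
Product: 9 (S)-5,7-bis(benzyloxy)-2-[3,4-bis(benzyloxy)phenyl]-2H-chromene
Conditions: RhCl(PPh3)3 (1.1 equiv), toluene, 90 °C, dark
Reagents that add atoms: none
Why: Tsuji–Wilkinson decarbonylation (oxidative addition of the formyl C–H bond, CO extrusion, vinyl–H reductive elimination) should replace CHO by H with C3=C4 left in place and C2 untouched (the descriptor changes from R to S only because the ring priorities change), the moderate temperature and exclusion of light guarding against electrocyclic ring opening.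

Step 5
Reactants: 9 (S)-5,7-bis(benzyloxy)-2-[3,4-bis(benzyloxy)phenyl]-2H-chromene
Product: 11 5,7,3',4'-tetra-O-benzyl-(+)-catechin [(2R,3S)], via C3 alkylborane 10 (not isolated)
Conditions: BH3·THF, THF, 0 °C to rt; then NaOH, H2O2, H2O, 0 °C
Reagents that add atoms: hydrogen peroxide, OO
Why: Hydroboration–oxidation, in which borane adds syn to the styrene-type C3=C4 bond with boron at the non-benzylic C3 (reinforced by the electron-rich ring A) on the face opposite the C2 aryl group, and oxidation with retention should give the 2,3-trans (3S) alcohol.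

Step 6
Reactants: 12 (−)-epicatechin
Product: 13 5,7,3',4'-tetra-O-benzyl-(−)-epicatechin [(2R,3R)]
Conditions: BnBr (4.2 equiv), K2CO3, DMF, 0 °C to rt, under Ar
Reagents that add atoms: benzyl bromide, BrCc1ccccc1
Why: Williamson etherification, in which K2CO3 deprotonates only the four phenols and leaves the secondary C3 hydroxyl and both stereocentres untouched.

Step 7
Reactants: 13 5,7,3',4'-tetra-O-benzyl-(−)-epicatechin [(2R,3R)]
Product: 15 5,7,3',4'-tetra-O-benzyl-4β-(2-ethoxyethoxy)epicatechin, via flavan-4-yl cation 14 (not isolated)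
Conditions: DDQ (2 equiv), 2-ethoxyethanol (excess), CH2Cl2, rt
Reagents that add atoms: 2-ethoxyethanol, CCOCCO
Why: Oxidative benzylic etherification, in which DDQ abstracts hydride from C4 (stabilised by the 5,7-dibenzyloxy ring A) and the alcohol traps cation 14 anti to the C3 hydroxyl, which should give the 4β ether.

Step 8
Reactants: 15 5,7,3',4'-tetra-O-benzyl-4β-(2-ethoxyethoxy)epicatechin; 11 5,7,3',4'-tetra-O-benzyl-(+)-catechin [(2R,3S)]
Product: 16 octa-O-benzyl procyanidin B1 [tetra-O-benzylepicatechin-(4β→8)-tetra-O-benzylcatechin]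
Conditions: TMSOTf (0.1 equiv), CH2Cl2, −78 °C; 11 in excess (3 equiv), excess recovered
Reagents that add atoms: none
Why: Friedel–Crafts-type flavan-4-yl arylation, in which TMSOTf ionises the C4–O bond of 15 and re-forms the flavan-4-yl cation of step 7, and C8 of 11 (the most nucleophilic position of ring A) attacks anti to the C3 hydroxyl and C2 aryl groups, which should give the 4β→8 bond (3,4-trans).

Step 9
Reactants: 15 5,7,3',4'-tetra-O-benzyl-4β-(2-ethoxyethoxy)epicatechin; 16 octa-O-benzyl procyanidin B1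
Product: 17 dodeca-O-benzyl trimer [tetra-O-benzylepicatechin-(4β→8)-tetra-O-benzylepicatechin-(4β→8)-tetra-O-benzylcatechin]
Conditions: TMSOTf (0.1 equiv), CH2Cl2, −78 °C; 16 in excess, excess recovered
Reagents that add atoms: none
Why: The same flavan-4-yl cation arylation (ionisation of 15 by TMSOTf), in which the only free C8 of 16 (in its upper epicatechin unit) should react in preference to the C6 positions and attack anti to the C3 hydroxyl again gives the 4β bond.

Step 10
Reactants: 15 5,7,3',4'-tetra-O-benzyl-4β-(2-ethoxyethoxy)epicatechin; 17 dodeca-O-benzyl trimer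
Product: 18 hexadeca-O-benzyl tetramer [tetra-O-benzylepicatechin-(4β→8)-tetra-O-benzylepicatechin-(4β→8)-tetra-O-benzylepicatechin-(4β→8)-tetra-O-benzylcatechin]
Conditions: TMSOTf (0.1 equiv), CH2Cl2, −78 °C; 17 in excess, excess recovered
Reagents that add atoms: none
Why: The same flavan-4-yl cation arylation (ionisation of 15 by TMSOTf) at the free C8 of the top unit of 17, with the low temperature and catalytic acid chosen to keep the existing interflavan bonds from ionising.

Step 11
Reactants: 18 hexadeca-O-benzyl tetramer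
Product: 19 epicatechin-(4β→8)-epicatechin-(4β→8)-epicatechin-(4β→8)-catechin (the target)
Conditions: H2 (1 atm), Pd(OH)2/C, THF/MeOH/H2O, rt
Reagents that add atoms: none
Why: Catalytic hydrogenolysis of the sixteen benzyl ethers under neutral conditions should leave the interflavan C4–C8 bonds, the ring C ethers and all stereocentres untouched.

Compound list

1 | 3,5-bis(benzyloxy)phenol | Oc1cc(OCc2ccccc2)cc(OCc2ccccc2)c1 | starting material
2 | 3,5-bis(benzyloxy)-2-(hydroxymethyl)phenol, present as its magnesium salt, not isolated | OCc1c(O)cc(OCc2ccccc2)cc1OCc1ccccc1 | intermediate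
3 | 2,4-bis(benzyloxy)-6-hydroxybenzaldehyde | O=Cc1c(O)cc(OCc2ccccc2)cc1OCc1ccccc1 | intermediate
4 | 3,4-bis(benzyloxy)benzaldehyde | O=Cc1ccc(OCc2ccccc2)c(OCc2ccccc2)c1 | starting material
5 | (E)-3-[3,4-bis(benzyloxy)phenyl]prop-2-enal | O=C/C=C/c1ccc(OCc2ccccc2)c(OCc2ccccc2)c1 | intermediate
6 | (E)-enamine of (3S)-3-[3,4-bis(benzyloxy)phenyl]-3-[3,5-bis(benzyloxy)-2-formylphenoxy]propanal with the (S)-pyrrolidine catalyst, not isolated | O=Cc1c(OCc2ccccc2)cc(OCc2ccccc2)cc1O[C@H](c1ccc(OCc2ccccc2)c(OCc2ccccc2)c1)/C=C/N1CCC[C@H]1C(O[Si](C)(C)C)(c1ccccc1)c1ccccc1 | intermediate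
7 | iminium 2-nitrobenzoate of (2S)-5,7-bis(benzyloxy)-2-[3,4-bis(benzyloxy)phenyl]-4-hydroxychromane-3-carbaldehyde with the (S)-pyrrolidine catalyst (C3 and C4 configuration not fixed, erased on dehydration), not isolated | c1ccccc1COc1cc(OCc3ccccc3)c2c(c1)O[C@H](c1ccc(OCc3ccccc3)c(OCc3ccccc3)c1)C(C=[N+]1CCC[C@H]1C(O[Si](C)(C)C)(c1ccccc1)c1ccccc1)C2O.[O-]C(=O)c1ccccc1[N+](=O)[O-] | intermediate
8 | (R)-5,7-bis(benzyloxy)-2-[3,4-bis(benzyloxy)phenyl]-2H-chromene-3-carbaldehyde | c1ccccc1COc1cc(OCc3ccccc3)c2c(c1)O[C@H](c1ccc(OCc3ccccc3)c(OCc3ccccc3)c1)C(C=O)=C2 | intermediate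
9 | (S)-5,7-bis(benzyloxy)-2-[3,4-bis(benzyloxy)phenyl]-2H-chromene (tetra-O-benzyl flav-3-ene) | c1ccccc1COc1cc(OCc3ccccc3)c2c(c1)O[C@H](c1ccc(OCc3ccccc3)c(OCc3ccccc3)c1)C=C2 | intermediate
10 | 2,3-trans 3-boryl-5,7,3',4'-tetrakis(benzyloxy)flavan (BH2 in the place of the 3-OH of 11), not isolated | c1ccccc1COc1cc(OCc3ccccc3)c2c(c1)O[C@H](c1ccc(OCc3ccccc3)c(OCc3ccccc3)c1)[C@@H](B)C2 | intermediate
11 | 5,7,3',4'-tetra-O-benzyl-(+)-catechin, (2R,3S) | c1ccccc1COc1cc(OCc3ccccc3)c2c(c1)O[C@H](c1ccc(OCc3ccccc3)c(OCc3ccccc3)c1)[C@@H](O)C2 | intermediate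
12 | (−)-epicatechin, (2R,3R) | Oc1cc(O)c2c(c1)O[C@H](c1ccc(O)c(O)c1)[C@H](O)C2 | starting material
13 | 5,7,3',4'-tetra-O-benzyl-(−)-epicatechin, (2R,3R) | c1ccccc1COc1cc(OCc3ccccc3)c2c(c1)O[C@H](c1ccc(OCc3ccccc3)c(OCc3ccccc3)c1)[C@H](O)C2 | intermediate
14 | C4 cation of 13 (2,3-cis flavan-4-yl cation, formed in step 7 beside DDQH− and re-formed from 15 in steps 8 to 10), not isolated | c1ccccc1COc1cc(OCc3ccccc3)c2c(c1)O[C@H](c1ccc(OCc3ccccc3)c(OCc3ccccc3)c1)[C@H](O)[CH+]2 | intermediate
15 | 5,7,3',4'-tetra-O-benzyl-4β-(2-ethoxyethoxy)epicatechin (2,3-cis, 3,4-trans) | c1ccccc1COc1cc(OCc3ccccc3)c2c(c1)O[C@H](c1ccc(OCc3ccccc3)c(OCc3ccccc3)c1)[C@H](O)[C@H]2OCCOCC | intermediate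
16 | octa-O-benzyl procyanidin B1, tetra-O-benzylepicatechin-(4β→8)-tetra-O-benzylcatechin | c1ccccc1COc1cc(OCc3ccccc3)c2c(c1)O[C@H](c1ccc(OCc3ccccc3)c(OCc3ccccc3)c1)[C@H](O)[C@H]2c1c(OCc3ccccc3)cc(OCc3ccccc3)c2c1O[C@H](c1ccc(OCc3ccccc3)c(OCc3ccccc3)c1)[C@@H](O)C2 | intermediate
17 | dodeca-O-benzyl trimer, tetra-O-benzylepicatechin-(4β→8)-tetra-O-benzylepicatechin-(4β→8)-tetra-O-benzylcatechin | c1ccccc1COc1cc(OCc3ccccc3)c2c(c1)O[C@H](c1ccc(OCc3ccccc3)c(OCc3ccccc3)c1)[C@H](O)[C@H]2c1c(OCc3ccccc3)cc(OCc3ccccc3)c2c1O[C@H](c1ccc(OCc3ccccc3)c(OCc3ccccc3)c1)[C@H](O)[C@H]2c1c(OCc3ccccc3)cc(OCc3ccccc3)c2c1O[C@H](c1ccc(OCc3ccccc3)c(OCc3ccccc3)c1)[C@@H](O)C2 | intermediate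
18 | hexadeca-O-benzyl tetramer, tetra-O-benzylepicatechin-(4β→8)-tetra-O-benzylepicatechin-(4β→8)-tetra-O-benzylepicatechin-(4β→8)-tetra-O-benzylcatechin (all sixteen phenols as benzyl ethers, four C3 hydroxyls free) | c1ccccc1COc1cc(OCc3ccccc3)c2c(c1)O[C@H](c1ccc(OCc3ccccc3)c(OCc3ccccc3)c1)[C@H](O)[C@H]2c1c(OCc3ccccc3)cc(OCc3ccccc3)c2c1O[C@H](c1ccc(OCc3ccccc3)c(OCc3ccccc3)c1)[C@H](O)[C@H]2c1c(OCc3ccccc3)cc(OCc3ccccc3)c2c1O[C@H](c1ccc(OCc3ccccc3)c(OCc3ccccc3)c1)[C@H](O)[C@H]2c1c(OCc3ccccc3)cc(OCc3ccccc3)c2c1O[C@H](c1ccc(OCc3ccccc3)c(OCc3ccccc3)c1)[C@@H](O)C2 | intermediate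
19 | epicatechin-(4β→8)-epicatechin-(4β→8)-epicatechin-(4β→8)-catechin, the target tetramer | Oc1cc(O)c2c(c1)O[C@H](c1ccc(O)c(O)c1)[C@H](O)[C@H]2c1c(O)cc(O)c2c1O[C@H](c1ccc(O)c(O)c1)[C@H](O)[C@H]2c1c(O)cc(O)c2c1O[C@H](c1ccc(O)c(O)c1)[C@H](O)[C@H]2c1c(O)cc(O)c2c1O[C@H](c1ccc(O)c(O)c1)[C@@H](O)C2 | target

Total step count: 11 steps.
Longest linear sequence: 8 steps (step 1, 3, 4, 5, 8, 9, 10, 11).

Steps most likely to fail

Step 3. The ring-closing aldol addition may be slow, because the formyl group of 3 is electron-rich and flanked by two ortho oxygen substituents. Reversible oxa-Michael addition to the electron-rich cinnamyl iminium ion may also erode the enantiomeric purity at C2. A partial loss could be corrected by recrystallisation of 11, and any remaining antipode becomes a separable diastereomer at 16. The fallback sets out from 3 and 5 and comes back at 9; it closes the same C3–C4 bond by ring-closing metathesis. Compound 3 is methylenated (Ph3P=CH2, 2.2 equiv, THF, 0 °C) to 3,5-bis(benzyloxy)-2-ethenylphenol F1. Compound 5 is reduced (NaBH4, CeCl3, MeOH, 0 °C) to (E)-3-[3,4-bis(benzyloxy)phenyl]prop-2-en-1-ol F2, which is converted (ClCO2Me, pyridine, CH2Cl2) to (E)-3-[3,4-bis(benzyloxy)phenyl]prop-2-enyl methyl carbonate F3. Asymmetric allylic etherification of the sodium phenoxide of F1 with F3 is then run with [Ir(cod)Cl]2 and a binaphthol-derived N,N-bis(1-phenylethyl)phosphoramidite ligand in THF, using the ligand enantiomer that delivers the (S)-ether. It should give the branched ether (S)-1,5-bis(benzyloxy)-3-{1-[3,4-bis(benzyloxy)phenyl]prop-2-enyloxy}-2-ethenylbenzene F4. Ring-closing metathesis (second-generation Grubbs catalyst, CH2Cl2, 40 °C) then forms C3=C4 and gives 9 with loss of ethylene.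

Step 4. Heating may racemise C2 through reversible oxa-6π ring opening of the 2H-chromene to an achiral ortho-quinone methide. A rhodium hydride may also move the double bond into the C2=C3 enol ether position, and CO extrusion from the hindered trisubstituted enal may stall.

Step 10. The electrophile may condense with itself through its own free C8. The cation may also attack C6 positions of the trimer, and the acid may ionise existing interflavan bonds and scramble the chain. The fallback sets out from 13 and 17 and comes back at 19; it blocks C8 of the last unit so that the electrophile can be used in excess. Compound 13 is brominated (NBS, CH2Cl2, −40 °C) to 8-bromo-5,7,3',4'-tetra-O-benzylepicatechin F5. Oxidation with DDQ and 2-ethoxyethanol gives 8-bromo-5,7,3',4'-tetra-O-benzyl-4β-(2-ethoxyethoxy)epicatechin F6. Coupling of F6 with 17 (TMSOTf, CH2Cl2, −78 °C) should give the 8-bromo hexadeca-O-benzyl tetramer F7. Hydrogenolysis (H2, Pd(OH)2/C, Et3N, THF/MeOH/H2O) removes the bromine and the sixteen benzyl groups together and gives 19.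

Further compounds

F1 | step 3 | 3,5-bis(benzyloxy)-2-ethenylphenol | C=Cc1c(O)cc(OCc2ccccc2)cc1OCc1ccccc1
F2 | step 3 | (E)-3-[3,4-bis(benzyloxy)phenyl]prop-2-en-1-ol | OC/C=C/c1ccc(OCc2ccccc2)c(OCc2ccccc2)c1
F3 | step 3 | (E)-3-[3,4-bis(benzyloxy)phenyl]prop-2-enyl methyl carbonate | COC(=O)OC/C=C/c1ccc(OCc2ccccc2)c(OCc2ccccc2)c1
F4 | step 3 | (S)-1,5-bis(benzyloxy)-3-{1-[3,4-bis(benzyloxy)phenyl]prop-2-enyloxy}-2-ethenylbenzene | C=Cc1c(OCc2ccccc2)cc(OCc2ccccc2)cc1O[C@H](c1ccc(OCc2ccccc2)c(OCc2ccccc2)c1)C=C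
F5 | step 10 | 8-bromo-5,7,3',4'-tetra-O-benzylepicatechin | c1ccccc1COc1cc(OCc3ccccc3)c2c(c1Br)O[C@H](c1ccc(OCc3ccccc3)c(OCc3ccccc3)c1)[C@H](O)C2
F6 | step 10 | 8-bromo-5,7,3',4'-tetra-O-benzyl-4β-(2-ethoxyethoxy)epicatechin | c1ccccc1COc1cc(OCc3ccccc3)c2c(c1Br)O[C@H](c1ccc(OCc3ccccc3)c(OCc3ccccc3)c1)[C@H](O)[C@H]2OCCOCC
F7 | step 10 | 8-bromo hexadeca-O-benzyl tetramer (bromine at C8 of the top unit) | c1ccccc1COc1cc(OCc3ccccc3)c2c(c1Br)O[C@H](c1ccc(OCc3ccccc3)c(OCc3ccccc3)c1)[C@H](O)[C@H]2c1c(OCc3ccccc3)cc(OCc3ccccc3)c2c1O[C@H](c1ccc(OCc3ccccc3)c(OCc3ccccc3)c1)[C@H](O)[C@H]2c1c(OCc3ccccc3)cc(OCc3ccccc3)c2c1O[C@H](c1ccc(OCc3ccccc3)c(OCc3ccccc3)c1)[C@H](O)[C@H]2c1c(OCc3ccccc3)cc(OCc3ccccc3)c2c1O[C@H](c1ccc(OCc3ccccc3)c(OCc3ccccc3)c1)[C@@H](O)C2
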